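The trans-hydroazulene is unmasked, both rings at once, from a cis-decalin. The feature exploited is the ring-fusion C5–H lying between the quaternary C1 and the oxygenated C6 (cyclopentane C1–C5; cycloheptene C1, C5–C10). In decalin 13 (ring A: C1–C6; ring B: C1, C6–C10) an equatorial C5 mesylate next to the tertiary C6 alcohol lets C1 shift from C6 to C5. This one semipinacol step contracts ring A to the cyclopentane, expands ring B to the seven-membered ring, sets the trans fusion by inversion at C5 and delivers C6 as a ketone. The precursor, an all-cis triol monomesylate, derives from a methylated Wieland–Miescher ketone.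

Key step: step 10

Remark on numbering: from compound 5 on, every ring carbon carries the number it has in the target (C1 quaternary C–CH3; C2, C3 CH2; C4 C(OH)(i-Pr); C5 ring-fusion CH; C6 C–O; C7 CH2; C8 C(CH3)=; C9 =CH; C10 C–O next to C1); β is the face of the C1 methyl, α the opposite face.

Step 1
Reactants: 1 5-methylcyclohexane-1,3-dione
Product: 2 2,5-dimethylcyclohexane-1,3-dione
Conditions: MeI, KOH, H2O/MeOH, 65 °C
Reagents that add atoms: iodomethane, CI
Why: C-alkylation of the cyclic 1,3-diketone enolate at the doubly activated C2, the standard way to 2-alkylcyclohexane-1,3-diones; no stereocentre of consequence is formed.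

Step 2
Reactants: 2 2,5-dimethylcyclohexane-1,3-dione; 3 but-3-en-2-one
Product: 4 2,5-dimethyl-2-(3-oxobutyl)cyclohexane-1,3-dione (cis/trans mixture, achiral)
Conditions: Et3N (cat.), THF, 23 °C
Reagents that add atoms: none
Why: Michael addition of the 1,3-dione to the enone builds the still prochiral quaternary carbon (future C1) between two enantiotopic ring carbonyls; the cis and trans isomers at the ring methyl converge in step 4.

Step 3
Reactants: 4 2,5-dimethyl-2-(3-oxobutyl)cyclohexane-1,3-dione
Product: 6 (8aS)-3,8a-dimethyl-3,4,8,8a-tetrahydronaphthalene-1,6(2H,7H)-dione, via cis-fused ketol 5 (not isolated)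
Conditions: (S)-proline (0.3 equiv), DMSO, 23 °C
Reagents that add atoms: none
Why: Hajos–Parrish–Eder–Sauer–Wiechert reaction: the proline enamine of the side-chain methyl ketone adds to one of the two enantiotopic ring carbonyls (6-enolendo-exo-trig aldol) and ketol 5 dehydrates, so the catalyst should set C1 as in the (S)-Wieland–Miescher ketone series.

Step 4
Reactants: 6 (8aS)-3,8a-dimethyl-3,4,8,8a-tetrahydronaphthalene-1,6(2H,7H)-dione
Product: 7 (8aS)-3,8a-dimethyl-4,7,8,8a-tetrahydronaphthalene-1,6-dione
Conditions: Pd(O2CCF3)2 (10 mol %), DMSO (20 mol %), O2 (1 atm), AcOH, 80 °C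
Reagents that add atoms: none
Why: Aerobic Pd-catalysed α,β-dehydrogenation of a ketone (Pd enolate, then β-hydride elimination): only the C10 ketone has an α-CH2 (C9) next to a β-C–H (C8), the existing enone should react far more slowly, and the C8 stereocentre of both epimers is erased.

Step 5
Reactants: 7 (8aS)-3,8a-dimethyl-4,7,8,8a-tetrahydronaphthalene-1,6-dione
Product: 8 4β-hydroxy-4α-isopropyl dienone (C5=C6, C8=C9, C10 ketone, 1β-CH3)
Conditions: i-PrMgCl, CeCl3, THF, −78 °C
Reagents that add atoms: isopropylmagnesium chloride, CC(C)[Mg]Cl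
Why: 1,2-addition of the weakly basic organocerium reagent to the unhindered ring A carbonyl (C4) rather than the neopentyl C10 carbonyl; axial attack on the face opposite the C1 methyl, as in additions to steroidal 4-en-3-ones, should place isopropyl α and the C4 hydroxyl β.

Step 6
Reactants: 8 4β-hydroxy-4α-isopropyl dienone
Product: 9 4β,10β-diol (C5=C6, C8=C9)
Conditions: NaBH4, CeCl3·7H2O, MeOH, −78 to −40 °C
Reagents that add atoms: none
Why: Luche 1,2-reduction of the ring B enone; hydride should approach C10 anti to the adjacent axial C1 methyl, as in the borohydride reduction of the Wieland–Miescher ketone, giving the 10β-alcohol cis to that methyl.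

Step 7
Reactants: 9 4β,10β-diol
Product: 10 10β-acetate of 9 (C4–OH free)
Conditions: Ac2O, Et3N, DMAP (cat.), CH2Cl2, 0 to 23 °C
Reagents that add atoms: acetic anhydride, CC(=O)OC(C)=O
Why: DMAP-catalysed acylation of the only secondary hydroxyl; the tertiary allylic C4 alcohol stays free because it has to direct the next step.

Step 8
Reactants: 10 10β-acetate
Product: 12 all-cis 4β,5β,6β-triol 10β-acetate (cis-decalin), via osmate ester 11 (not isolated)
Conditions: OsO4 (1.05 equiv), TMEDA (1.1 equiv), CH2Cl2, −78 °C; then aq. Na2SO3, THF, 50 °C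
Reagents that add atoms: osmium tetroxide, O=[Os](=O)(=O)=O
Why: Hydrogen-bond-directed syn-dihydroxylation of a cyclic allylic alcohol: the pseudoaxial C4–OH should deliver the OsO4·TMEDA complex to the β face of C5=C6, setting C5 and C6 and the cis ring fusion, while C8=C9 has no hydrogen-bond donor and is deactivated by the allylic acetate.

Step 9
Reactants: 12 all-cis triol 10β-acetate
Product: 13 5β-mesylate of 12
Conditions: MsCl, pyridine, DMAP (cat.), CH2Cl2, 0 °C
Reagents that add atoms: methanesulfonyl chloride, CS(=O)(=O)Cl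
Why: Sulfonylation of the only secondary hydroxyl (C5); the two flanking tertiary alcohols should not react with MsCl in pyridine.

Step 10
Reactants: 13 5β-mesylate
Product: 15 trans-fused hydroazulenone (10β-OAc, 4β-OH, 4α-i-Pr, 5α-H, C6 ketone), via bis(diethylaluminium) alkoxide 14 (not isolated)
Conditions: Et3Al (3 equiv), CH2Cl2, −78 to 0 °C; then aq. Rochelle salt, 0 °C
Reagents that add atoms: none
Why: Et3Al converts both tertiary hydroxyls into aluminium alkoxides and activates the mesylate; as the C5–O bond ionises, the antiperiplanar C6–C1 bond shifts to C5 and the C6 alkoxide oxygen becomes the ketone. The closest known reaction is the semipinacol rearrangement of vicinal diol monosulfonates, which is established for turning decalin diol monosulfonates into hydroazulenones. Neither ring is closed end to end: both arise from the one suprafacial 1,2-shift through a three-centre transition state (backside displacement of mesylate at C5 by the C6–C1 σ-bond), so ring A loses C6 (six to five) and ring B gains C5 (six to seven). C5 is inverted (C1 enters anti to the 5β-mesylate, leaving H-5 α and trans to the 1β-methyl) and C1 migrates with retention, both controlled by the configurations set in steps 3 and 8. The step needs C1 rather than C3, C7 or isopropyl to migrate: in the ring A chair locked by the equatorial isopropyl group (4-OH and 6-OH axial, 5-OMs equatorial) only the ring bonds C6–C1 and C4–C3 are antiperiplanar to C5–O, and the fully substituted C1 should migrate far better than the primary C3. Elimination and epoxide formation are excluded because C4 and C6 carry no hydrogen and both oxygens are cis to the mesylate; the base-sensitive product is quenched cold and reduced at once.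

Step 11
Reactants: 15 trans-fused hydroazulenone
Product: 17 4β,6α-diol 10β-acetate, via alkoxy(diacetoxy)borohydride 16 (not isolated)
Conditions: Me4NBH(OAc)3, MeCN/AcOH (1:1), −30 °C
Reagents that add atoms: none
Why: Evans–Saksena reduction: the C4 hydroxyl binds the triacetoxyborohydride and delivers hydride to the β face of the C6 ketone, so the new hydroxyl should be α (anti-1,3-diol, cis to H-5).

Step 12
Reactants: 17 4β,6α-diol 10β-acetate; 18 4-methoxybenzoyl chloride
Product: 19 CNP0256979.3 (10β-acetoxy-4β-hydroxy-6α-(4-methoxybenzoyloxy) daucane-type 8-ene)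
Conditions: Et3N, DMAP (cat.), CH2Cl2, 0 to 23 °C
Reagents that add atoms: none
Why: DMAP-catalysed acylation of the secondary C6 alcohol; the tertiary C4 alcohol should be inert under these conditions.

Compound list

1 | 5-methylcyclohexane-1,3-dione | CC1CC(=O)CC(=O)C1 | starting material
2 | 2,5-dimethylcyclohexane-1,3-dione | CC1CC(=O)C(C)C(=O)C1 | intermediate
3 | but-3-en-2-one (methyl vinyl ketone) | CC(=O)C=C | starting material
4 | 2,5-dimethyl-2-(3-oxobutyl)cyclohexane-1,3-dione, cis/trans mixture, achiral | CC(=O)CCC1(C)C(=O)CC(C)CC1=O | intermediate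
5 | cis-fused ketol: 6β-hydroxy-1β,8-dimethyldecalin-4,10-dione (C8 epimers; 6-OH cis to the C1 methyl) | C[C@]12CCC(=O)C[C@@]1(O)CC(C)CC2=O | intermediate (not isolated)
6 | (8aS)-3,8a-dimethyl-3,4,8,8a-tetrahydronaphthalene-1,6(2H,7H)-dione, C3 epimers (target numbering: C4 and C10 ketones, C5=C6, 1β-CH3, 8-CH3) | C[C@]12CCC(=O)C=C1CC(C)CC2=O | intermediate
7 | (8aS)-3,8a-dimethyl-4,7,8,8a-tetrahydronaphthalene-1,6-dione (target numbering: C4 and C10 ketones, C5=C6, C8=C9) | C[C@]12CCC(=O)C=C1CC(C)=CC2=O | intermediate
8 | (6R,8aS)-6-hydroxy-3,8a-dimethyl-6-(propan-2-yl)-6,7,8,8a-tetrahydronaphthalen-1(4H)-one (target numbering: 4β-OH, 4α-i-Pr, C10 ketone) | C[C@]12CC[C@@](O)(C(C)C)C=C1CC(C)=CC2=O | intermediate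
9 | 4β,10β-dihydroxy-4α-isopropyl-1β,8-dimethyl decalin with C5=C6 and C8=C9 (10-OH cis to the C1 methyl) | C[C@]12CC[C@@](O)(C(C)C)C=C1CC(C)=C[C@@H]2O | intermediate
10 | 10β-acetate of 9 | C[C@]12CC[C@@](O)(C(C)C)C=C1CC(C)=C[C@@H]2OC(C)=O | intermediate
11 | cyclic osmate ester of the 5β,6β-diol (hexavalent osmium, TMEDA-ligated), C4–OH free | C[C@]12CC[C@@](O)(C(C)C)[C@@H]3O[Os-2]4(=O)(=O)([N+](C)(C)CC[N+]4(C)C)O[C@]13CC(C)=C[C@@H]2OC(C)=O | intermediate (not isolated)
12 | cis-decalin 4β,5β,6β-triol 10β-acetate (4α-i-Pr, 1β-CH3, C8=C9; all four oxygens and the C1 methyl on the β face) | C[C@]12CC[C@@](O)(C(C)C)[C@H](O)[C@@]1(O)CC(C)=C[C@@H]2OC(C)=O | intermediate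
13 | 5β-methanesulfonate of 12 | C[C@]12CC[C@@](O)(C(C)C)[C@H](OS(C)(=O)=O)[C@@]1(O)CC(C)=C[C@@H]2OC(C)=O | intermediate
14 | 4,6-bis(diethylaluminium) alkoxide of 13 | C[C@]12CC[C@@](O[Al](CC)CC)(C(C)C)[C@H](OS(C)(=O)=O)[C@@]1(O[Al](CC)CC)CC(C)=C[C@@H]2OC(C)=O | intermediate (not isolated)
15 | trans-fused hydroazulenone: 10β-acetoxy-4β-hydroxy-4α-isopropyl-1β,8-dimethyl-5α-H bicyclo[5.3.0]dec-8-en-6-one (target numbering) | CC1=C[C@H](OC(C)=O)[C@@]2(C)CC[C@@](O)(C(C)C)[C@@H]2C(=O)C1 | intermediate
16 | C4–O-bound diacetoxyborohydride of 15, tetramethylammonium salt | CC1=C[C@H](OC(C)=O)[C@@]2(C)CC[C@@](O[BH-](OC(C)=O)OC(C)=O)(C(C)C)[C@@H]2C(=O)C1.C[N+](C)(C)C | intermediate (not isolated)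
17 | 10β-acetoxy-4β,6α-dihydroxy-4α-isopropyl-1β,8-dimethyl-5α-H bicyclo[5.3.0]dec-8-ene (6-OH cis to H-5) | CC1=C[C@H](OC(C)=O)[C@@]2(C)CC[C@@](O)(C(C)C)[C@@H]2[C@@H](O)C1 | intermediate
18 | 4-methoxybenzoyl chloride | COc1ccc(cc1)C(Cl)=O | starting material
19 | CNP0256979.3: 6α-(4-methoxybenzoate) of 17 | COc1ccc(C(=O)O[C@H]2CC(C)=C[C@H](OC(C)=O)[C@@]3(C)CC[C@@](O)(C(C)C)[C@H]23)cc1 | target

Total step count: 12. Longest linear sequence: 12 steps (1 to 19).

Steps most likely to fail

Step 8. The osmium reagent has to be delivered to the β face right next to the axial C1 methyl. If the hydrogen bond to the C4 hydroxyl does not outweigh this hindrance, oxidation may drift to the α face or to the C8=C9 alkene. The fallback sets out from 10 and comes back at 12 by a Woodward cis-hydroxylation, which puts both oxygens on the face opposite to the one first attacked by the electrophile. I2 and AgOAc in AcOH should add iodine to the open α face and acetate trans to it, giving the trans iodo acetate F1. On adding water and warming, the neighbouring acetate displaces iodide through a 1,3-dioxolan-2-ylium ion, which collapses to the 5β,6β-diol monoacetate F2. K2CO3 in MeOH removes both acetates to give the tetraol F3. One equivalent of Ac2O in pyridine at 0 °C should then acetylate only the allylic C10 hydroxyl, because the C5 hydroxyl lies between two fully substituted carbons, and this returns 12.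

Step 10. If the C4 alkoxide competes as the electron donor, C3 may migrate instead of C1 and ring A would contract to an acylcyclopentane; the Lewis acid may also ionise the allylic acetate. The fallback sets out from 10 and comes back at 15. The osmate ester 11 of step 8 is isolated instead of being cleaved. With the C5 and C6 oxygens tied up in the osmate, TESOTf and 2,6-lutidine silylate the only free hydroxyl to give the 4-O-triethylsilyl osmate ester F4. Aqueous Na2SO3 frees the 4-O-silyl 5β,6β-diol F5, and MsCl in pyridine gives the 4-O-silyl 5β-mesylate F6. Et3Al can now form only the C6 diethylaluminium alkoxide F7, which should rearrange to the 4-O-silyl hydroazulenone F8. HF·pyridine in MeCN removes the silyl group and returns 15.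

Step 4. The catalyst has to dehydrogenate the hindered C10 ketone while leaving the ring A enone alone. Further dehydrogenation of that enone to a dienone, or acid-promoted migration of the new double bond, would erode the material. The fallback sets out from 6 and comes back at 7. Triethyl orthoformate and TsOH in EtOH should convert only the enone into the ethyl dienol ether F9, the neopentyl C10 ketone being left alone as in steroidal 4-ene-3,17-diones. LDA and TMSCl at −78 °C give the C10 trimethylsilyl enol ether F10. Stoichiometric Pd(OAc)2 in MeCN (Saegusa–Ito oxidation) gives the ring B enone still carrying the dienol ether F11. Dilute HCl in THF hydrolyses the dienol ether back to the ring A enone and returns 7.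

Further compounds

F1 | step 8 | 6β-acetoxy-5α-iodo adduct of 10 (trans iodo acetate) | C[C@]12CC[C@@](O)(C(C)C)[C@@H](I)[C@@]1(OC(C)=O)CC(C)=C[C@@H]2OC(C)=O
F2 | step 8 | 5β,10β-diacetoxy-4β,6β-diol (cis-diol monoacetate) | C[C@]12CC[C@@](O)(C(C)C)[C@H](OC(C)=O)[C@@]1(O)CC(C)=C[C@@H]2OC(C)=O
F3 | step 8 | 4β,5β,6β,10β-tetraol | C[C@]12CC[C@@](O)(C(C)C)[C@H](O)[C@@]1(O)CC(C)=C[C@@H]2O
F4 | step 10 | 4-O-triethylsilyl ether of osmate ester 11 | C[C@]12CC[C@@](O[Si](CC)(CC)CC)(C(C)C)[C@@H]3O[Os-2]4(=O)(=O)([N+](C)(C)CC[N+]4(C)C)O[C@]13CC(C)=C[C@@H]2OC(C)=O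
F5 | step 10 | 4-O-triethylsilyl 5β,6β-diol 10β-acetate | C[C@]12CC[C@@](O[Si](CC)(CC)CC)(C(C)C)[C@H](O)[C@@]1(O)CC(C)=C[C@@H]2OC(C)=O
F6 | step 10 | 4-O-triethylsilyl 5β-mesylate | C[C@]12CC[C@@](O[Si](CC)(CC)CC)(C(C)C)[C@H](OS(C)(=O)=O)[C@@]1(O)CC(C)=C[C@@H]2OC(C)=O
F7 | step 10 | 6-O-diethylaluminium alkoxide of F6 | C[C@]12CC[C@@](O[Si](CC)(CC)CC)(C(C)C)[C@H](OS(C)(=O)=O)[C@@]1(O[Al](CC)CC)CC(C)=C[C@@H]2OC(C)=O
F8 | step 10 | 4-O-triethylsilyl ether of hydroazulenone 15 | CC1=C[C@H](OC(C)=O)[C@@]2(C)CC[C@@](O[Si](CC)(CC)CC)(C(C)C)[C@@H]2C(=O)C1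
F9 | step 4 | C4 ethyl dienol ether of 6 (C4=C5, C6=C7, C10 ketone, C8 epimers) | CCOC1=CC2=CC(C)CC(=O)[C@@]2(C)CC1
F10 | step 4 | C10 trimethylsilyl enol ether of F9 | CCOC1=CC2=CC(C)C=C(O[Si](C)(C)C)[C@@]2(C)CC1
F11 | step 4 | C4 ethyl dienol ether of 7 (C8=C9 enone at C10) | CCOC1=CC2=CC(C)=CC(=O)[C@@]2(C)CC1
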